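**Retrosynthetic overview**
- Garcinisidone D is opened at the lactone C(=O)–O bond of the seven-membered dioxepinone and at the ring A pyran, giving an aryloxy-pyranoquinone methyl ester in which the quinone is the latent ring B hydroquinone.
- The diaryl ether C–O bond is cut to a ring A phenol (prenyl and 1,1-dimethylpropargyl ether already in place) and a 6-chloro-pyranoquinone (addition–elimination).
- The ring B pyranoquinone comes from 2,5-dihydroxy-1,4-benzoquinone and prenal (Knoevenagel/oxa-6π, regiochemistry fixed by symmetry); the ring A phenol comes from methyl 2,4,6-trihydroxybenzoate, prenyl bromide and 3-chloro-3-methylbut-1-yne.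
- Ring order: ring B pyran first (step 1); then the seven-membered dioxepinone and the ring A pyran together in the last operation (step 5); both benzene rings are bought.

Assumption: the target has no stereocentre, stereogenic axis or stereogenic double bond, so it is achiral and no step needs stereocontrol.
Depsidone numbering used in names: C1–C4 and C4a (ring A), O5, C5a, C6–C9 and C9a (ring B), O10, C11 (C=O), C11a.

**Route**

Step 1
Reactants: 1 DHBQ (2,5-dihydroxy-1,4-benzoquinone); 2 prenal (3-methylbut-2-enal)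
Product: 3 6-hydroxy-2,2-dimethyl-2H-chromene-5,8-dione
Conditions: pyridine, 90 °C, 2 added slowly to 1 (2 equiv); excess 1 filtered off from CH2Cl2
Reagents that add atoms: prenal 2, CC(C)=CC=O
Why: The vinylogous acid 1 reacts like a cyclic 1,3-dicarbonyl, so Knoevenagel condensation with the enal and oxa-6π electrocyclisation of the 1-oxatriene (formal [3+3] annulation, as known for 2-hydroxy-1,4-naphthoquinone) closes the ring B pyran; the symmetry of 1 leaves only one constitution, excess 1 limits double annulation, and no stereocentre is formed.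

Step 2
Reactants: 4 methyl 2,4,6-trihydroxybenzoate; 5 prenyl bromide (1-bromo-3-methylbut-2-ene)
Product: 6 methyl 2,4,6-trihydroxy-3-(3-methylbut-2-en-1-yl)benzoate
Conditions: 5 (0.8 equiv), DBU, THF, 0 °C → rt
Reagents that add atoms: prenyl bromide 5, CC(C)=CCBr
Why: C-alkylation of the ambident phloroglucinol-type phenoxide gives one mono-C-prenyl isomer because the two free ring positions are equivalent; sub-stoichiometric 5 curbs polyprenylation, and no stereocentre is formed.

Step 3
Reactants: 6 methyl 2,4,6-trihydroxy-3-(3-methylbut-2-en-1-yl)benzoate; 7 3-chloro-3-methylbut-1-yne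
Product: 8 methyl 2,6-dihydroxy-3-(3-methylbut-2-en-1-yl)-4-[(2-methylbut-3-yn-2-yl)oxy]benzoate
Conditions: K2CO3, KI (cat.), CuI (cat.), acetone, 50 °C
Reagents that add atoms: 3-chloro-3-methylbut-1-yne 7, CC(C)(Cl)C#C
Why: Copper-catalysed O-propargylation (Williamson-type etherification via the copper acetylide of 7) goes to the 4-OH, the most acidic hydroxyl and the only one not hydrogen-bonded to the ester; no stereocentre is formed.

Step 4
Reactants: 3 6-hydroxy-2,2-dimethyl-2H-chromene-5,8-dione; 8 methyl 2,6-dihydroxy-3-(3-methylbut-2-en-1-yl)-4-[(2-methylbut-3-yn-2-yl)oxy]benzoate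
Product: 10 methyl 2-[(2,2-dimethyl-5,8-dioxo-5,8-dihydro-2H-chromen-6-yl)oxy]-6-hydroxy-5-(3-methylbut-2-en-1-yl)-4-[(2-methylbut-3-yn-2-yl)oxy]benzoate, via chloroquinone 9 (not isolated)
Conditions: 3, (COCl)2, DMF (cat.), CH2Cl2, 0 °C → rt; evaporate; then 8, Cs2CO3, MeCN, 0 °C → rt
Reagents that add atoms: none
Why: Vilsmeier-type conversion of the vinylogous acid into its vinylogous acid chloride is followed by addition–elimination (SNAr-type substitution on a haloquinone) at C6, the carbon β to the carbonyl not deactivated by the pyran oxygen; the 6-OH of 8 (flanked by H) is more acidic and much less hindered than the prenyl-flanked 2-OH, the neighbouring ring carbon is shielded by the tertiary ether, and no stereocentre is formed.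

Step 5
Reactants: 10 methyl 2-[(2,2-dimethyl-5,8-dioxo-5,8-dihydro-2H-chromen-6-yl)oxy]-6-hydroxy-5-(3-methylbut-2-en-1-yl)-4-[(2-methylbut-3-yn-2-yl)oxy]benzoate
Product: 13 garcinisidone D, via hydroquinone ester 11 (not isolated), via propargyl ether depsidone 12 (not isolated)
Conditions: Na2S2O4, THF/H2O, rt; extract and dry under Ar; then Cs2CO3 (0.3 equiv), 4 Å MS, NMP, 70 °C → 135 °C, Ar sweep
Reagents that add atoms: none
Why: Proposed new method: dithionite reduction unmasks hydroquinone 11, whose 5-OH is the only hydroxyl ortho to the diaryl ether oxygen and sits next to the ester, so phenoxide transesterification closes the seven-membered lactone and is driven by stripping methanol, after which the aryl 1,1-dimethylpropargyl ether undergoes aromatic Claisen rearrangement, [1,5]-H shift and oxa-6π electrocyclisation at the only free ortho carbon (C4) to close the ring A pyran, so two rings form in one operation; the closest known reaction types are carbodiimide or anhydride lactonisation of 2-(2-hydroxyaryloxy)benzoic acids to depsidones and the thermal propargyl aryl ether to 2,2-dimethylchromene rearrangement; no stereocentre is formed.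

**Compound list**
1 | 2,5-dihydroxy-1,4-benzoquinone (DHBQ) | O=C1C=C(O)C(=O)C=C1O | starting material
2 | 3-methylbut-2-enal (prenal) | CC(C)=CC=O | starting material
3 | 6-hydroxy-2,2-dimethyl-2H-chromene-5,8-dione | CC1(C)C=CC2=C(O1)C(=O)C=C(O)C2=O | intermediate
4 | methyl 2,4,6-trihydroxybenzoate | COC(=O)c1c(O)cc(O)cc1O | starting material
5 | 1-bromo-3-methylbut-2-ene (prenyl bromide) | CC(C)=CCBr | starting material
6 | methyl 2,4,6-trihydroxy-3-(3-methylbut-2-en-1-yl)benzoate | COC(=O)c1c(O)cc(O)c(CC=C(C)C)c1O | intermediate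
7 | 3-chloro-3-methylbut-1-yne | CC(C)(Cl)C#C | starting material
8 | methyl 2,6-dihydroxy-3-(3-methylbut-2-en-1-yl)-4-[(2-methylbut-3-yn-2-yl)oxy]benzoate | COC(=O)c1c(O)cc(OC(C)(C)C#C)c(CC=C(C)C)c1O | intermediate
9 | 6-chloro-2,2-dimethyl-2H-chromene-5,8-dione (not isolated) | CC1(C)C=CC2=C(O1)C(=O)C=C(Cl)C2=O | intermediate
10 | methyl 2-[(2,2-dimethyl-5,8-dioxo-5,8-dihydro-2H-chromen-6-yl)oxy]-6-hydroxy-5-(3-methylbut-2-en-1-yl)-4-[(2-methylbut-3-yn-2-yl)oxy]benzoate | COC(=O)c1c(O)c(CC=C(C)C)c(OC(C)(C)C#C)cc1OC1=CC(=O)C2=C(C=CC(C)(C)O2)C1=O | intermediate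
11 | methyl 2-[(5,8-dihydroxy-2,2-dimethyl-2H-chromen-6-yl)oxy]-6-hydroxy-5-(3-methylbut-2-en-1-yl)-4-[(2-methylbut-3-yn-2-yl)oxy]benzoate (not isolated) | COC(=O)c1c(O)c(CC=C(C)C)c(OC(C)(C)C#C)cc1Oc1cc(O)c2OC(C)(C)C=Cc2c1O | intermediate
12 | 1,7-dihydroxy-2-(3-methylbut-2-en-1-yl)-3-[(2-methylbut-3-yn-2-yl)oxy]-11H-dibenzo[b,e][1,4]dioxepin-11-one carrying a 2,2-dimethyl-2H-pyran fused through O at C8 and CH=CH at C9 (not isolated) | C#CC(C)(C)Oc1cc2Oc3cc(O)c4OC(C)(C)C=Cc4c3OC(=O)c2c(O)c1CC=C(C)C | intermediate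
13 | garcinisidone D: 1,7-dihydroxy-2-(3-methylbut-2-en-1-yl) depsidone with 2,2-dimethyl-2H-pyrans fused at C3(O)–C4 and C8(O)–C9; achiral | CC(C)=CCc1c(O)c2c(c3c1OC(C)(C)C=C3)Oc1cc(O)c3c(c1OC2=O)C=CC(C)(C)O3 | target

**Step count**
Total steps: 5. Longest linear sequence: 4 steps (4 to 6 to 8 to 10 to 13, that is steps 2, 3, 4 and 5).

**Steps most likely to fail**

Step 5. The lactone closure is a transesterification of a hindered, hydrogen-bonded methyl ester to an aryl ester and may stall or reopen; the Claisen part is the safe half. Fallback, setting out from 8 and coming back at 12: the methyl ester of 8 is cleaved first (KOtBu/H2O, DMSO, rt) to 2,6-dihydroxy-3-(3-methylbut-2-en-1-yl)-4-[(2-methylbut-3-yn-2-yl)oxy]benzoic acid F1. Its dicaesium salt is coupled with chloroquinone 9 (made from 3 as in step 4) to give 2-[(2,2-dimethyl-5,8-dioxo-5,8-dihydro-2H-chromen-6-yl)oxy]-6-hydroxy-5-(3-methylbut-2-en-1-yl)-4-[(2-methylbut-3-yn-2-yl)oxy]benzoic acid F2. Na2S2O4 reduction gives 2-[(5,8-dihydroxy-2,2-dimethyl-2H-chromen-6-yl)oxy]-6-hydroxy-5-(3-methylbut-2-en-1-yl)-4-[(2-methylbut-3-yn-2-yl)oxy]benzoic acid F3. The lactone is then closed by carbodiimide activation of the free acid (EDC·HCl, CH2Cl2, 0 °C) instead of transesterification, giving 12, which is heated (NMP, 135 °C) to 13 as in the second half of step 5.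

Step 4. The phenoxide of 8 is ambident and electron-rich: attack through its free ring carbon, electron transfer to the quinone, or arylation of the wrong ortho-hydroxyl may compete, and the chloride of 3 could form in part as the ortho-quinone isomer. The constitution of 10 should be checked by HMBC and NOE. Fallback, setting out from 8 and coming back at 13: the Claisen cascade is run first (8, NMP, 135 °C) to give methyl 5,7-dihydroxy-2,2-dimethyl-8-(3-methylbut-2-en-1-yl)-2H-chromene-6-carboxylate F4, which has no free ring carbon and no alkyne. F4 is coupled with 9 (Cs2CO3, MeCN) to give methyl 5-[(2,2-dimethyl-5,8-dioxo-5,8-dihydro-2H-chromen-6-yl)oxy]-7-hydroxy-2,2-dimethyl-8-(3-methylbut-2-en-1-yl)-2H-chromene-6-carboxylate F5; the 5-OH next to the pyran CH is expected to react ahead of the prenyl-flanked 7-OH, but this selectivity is less secure than in step 4. Na2S2O4 reduction gives methyl 5-[(5,8-dihydroxy-2,2-dimethyl-2H-chromen-6-yl)oxy]-7-hydroxy-2,2-dimethyl-8-(3-methylbut-2-en-1-yl)-2H-chromene-6-carboxylate F6, and base-catalysed lactonisation (Cs2CO3 cat., 4 Å MS, NMP, 80 °C) gives 13 directly.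

Step 1. Quinone 1 has two equivalent nucleophilic carbons, so bis-pyrano products and poor mass balance are possible. Fallback, setting out from 1 and coming back at 3: 1 is desymmetrised before annulation. Acid-catalysed methylation (MeOH, H2SO4 cat., reflux) gives 2,5-dimethoxy-1,4-benzoquinone F7. Half-hydrolysis (1 equiv aqueous NaOH, then acid) gives 2-hydroxy-5-methoxy-1,4-benzoquinone F8, which has a single nucleophilic carbon. Annulation with prenal 2 (pyridine, 90 °C) gives 6-methoxy-2,2-dimethyl-2H-chromene-5,8-dione F9, and hydrolysis of this vinylogous ester (aqueous NaOH, THF, then acid) gives 3.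

**Further compounds**
F1 | step 5 | 2,6-dihydroxy-3-(3-methylbut-2-en-1-yl)-4-[(2-methylbut-3-yn-2-yl)oxy]benzoic acid | OC(=O)c1c(O)cc(OC(C)(C)C#C)c(CC=C(C)C)c1O
F2 | step 5 | 2-[(2,2-dimethyl-5,8-dioxo-5,8-dihydro-2H-chromen-6-yl)oxy]-6-hydroxy-5-(3-methylbut-2-en-1-yl)-4-[(2-methylbut-3-yn-2-yl)oxy]benzoic acid | OC(=O)c1c(O)c(CC=C(C)C)c(OC(C)(C)C#C)cc1OC1=CC(=O)C2=C(C=CC(C)(C)O2)C1=O
F3 | step 5 | 2-[(5,8-dihydroxy-2,2-dimethyl-2H-chromen-6-yl)oxy]-6-hydroxy-5-(3-methylbut-2-en-1-yl)-4-[(2-methylbut-3-yn-2-yl)oxy]benzoic acid | OC(=O)c1c(O)c(CC=C(C)C)c(OC(C)(C)C#C)cc1Oc1cc(O)c2OC(C)(C)C=Cc2c1O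
F4 | step 4 | methyl 5,7-dihydroxy-2,2-dimethyl-8-(3-methylbut-2-en-1-yl)-2H-chromene-6-carboxylate | COC(=O)c1c(O)c(CC=C(C)C)c2OC(C)(C)C=Cc2c1O
F5 | step 4 | methyl 5-[(2,2-dimethyl-5,8-dioxo-5,8-dihydro-2H-chromen-6-yl)oxy]-7-hydroxy-2,2-dimethyl-8-(3-methylbut-2-en-1-yl)-2H-chromene-6-carboxylate | COC(=O)c1c(O)c(CC=C(C)C)c2OC(C)(C)C=Cc2c1OC1=CC(=O)C2=C(C=CC(C)(C)O2)C1=O
F6 | step 4 | methyl 5-[(5,8-dihydroxy-2,2-dimethyl-2H-chromen-6-yl)oxy]-7-hydroxy-2,2-dimethyl-8-(3-methylbut-2-en-1-yl)-2H-chromene-6-carboxylate | COC(=O)c1c(O)c(CC=C(C)C)c2OC(C)(C)C=Cc2c1Oc1cc(O)c2OC(C)(C)C=Cc2c1O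
F7 | step 1 | 2,5-dimethoxy-1,4-benzoquinone | COC1=CC(=O)C(OC)=CC1=O
F8 | step 1 | 2-hydroxy-5-methoxy-1,4-benzoquinone | COC1=CC(=O)C(O)=CC1=O
F9 | step 1 | 6-methoxy-2,2-dimethyl-2H-chromene-5,8-dione | COC1=CC(=O)C2=C(C=CC(C)(C)O2)C1=O
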